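## Retrosynthetic overview

- Target 26 ← acetylation of the tertiary 4α-OH and Yamaguchi angeloylation of the 3α-OH of cis-diol 22 ← Woodward cis-hydroxylation of the C3=C4 alkene of cis-eudesm-3-en-8-one 18 on the α face, with base equilibration of C7.
- Feature: in ring B (C5–C10) the C8 ketone with its C7 α-carbon is an enolate, and the C5–C6 bond next to the cis C5/C10 fusion is the new σ bond of an oxy-Cope shift. The C3=C4 alkene that the shift leaves in ring A is where the two oxygens go.
- Key disconnection: 18 ← anionic oxy-Cope of bicyclo[2.2.2]octenol 15, forming C5–C6 and breaking the non-target C3–C8 bond.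
- 15 ← (1R,4R)-enone 10 + alkenyl metal from 3-methylbutan-2-one (Shapiro); 10 ← double Michael of 1 with 2, saponification, resolution, oxidative decarboxylation.
- Ring order: the cage first (future ring A plus a temporary two-carbon bridge), then ring B by the sigmatropic shift.

Key step: step 7

Remarks and assumptions:
- Decalins carry eudesmane numbering (ring A: C1–C5, C10; ring B: C5–C10; C14 on C10, C15 on C4; α is the face opposite C14). Cage atoms C1, C2, C3, C4, C5, C6, C7, C8 become C3, C8, C9, C10, C5, C4, C2, C1; the alkenyl CH2 becomes C6 and its inner carbon C7.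
- Which enantiomer of 1-phenylethylamine forms the less soluble salt with the (1R,2R,3S,4R)-acid is to be established on the first run.
- C7 is drawn without configuration in 18–21 because both epimers are carried forward; it is fixed in step 9.

## Route

Step 1
Reactants: 1 3-methylcyclohex-2-en-1-one; 2 methyl (E)-but-2-enoate
Product: 6 methyl rac-(1R,2R,3S,4R)-1,3-dimethyl-5-oxobicyclo[2.2.2]octane-2-carboxylate, via lithium dienolate 3 (not isolated), via ester enolate 4 (not isolated), via bicyclic enolate 5 (not isolated)
Conditions: LiN(iPr)2, THF, −78 °C; 2, −78 °C → rt; 1 M HCl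
Reagents that add atoms: none
Why: Kinetic α′-deprotonation gives the cross-conjugated dienolate, which adds to the crotonate, and the resulting ester enolate closes onto the enone β-carbon (double Michael reaction); the trans methyl/ester relation follows from the E-alkene, the ester is expected syn to the keto bridge, and both of these centres are erased in step 4.

Step 2
Reactants: 6 methyl rac-(1R,2R,3S,4R)-1,3-dimethyl-5-oxobicyclo[2.2.2]octane-2-carboxylate
Product: 7 rac-(1R,2R,3S,4R)-1,3-dimethyl-5-oxobicyclo[2.2.2]octane-2-carboxylic acid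
Conditions: KOH, MeOH/H2O, 60 °C; then HCl
Reagents that add atoms: potassium hydroxide, [K+].[OH-]
Why: Plain ester saponification; the ketone cannot enolise toward the bridgehead and the trans arrangement at C2/C3 is the more stable one, so no centre should change.

Step 3
Reactants: 7 rac-(1R,2R,3S,4R)-1,3-dimethyl-5-oxobicyclo[2.2.2]octane-2-carboxylic acid
Product: 8 1-phenylethylammonium (1R,2R,3S,4R)-1,3-dimethyl-5-oxobicyclo[2.2.2]octane-2-carboxylate
Conditions: enantiopure PhCH(Me)NH2 (1 equiv, whichever hand crystallises with the drawn acid), EtOAc/EtOH, recrystallise to constant rotation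
Reagents that add atoms: 1-phenylethylamine, CC(N)c1ccccc1
Why: Classical resolution by crystallisation of diastereomeric ammonium carboxylate salts, which fixes the absolute configuration of the two bridgeheads (later C10, and through it C5).

Step 4
Reactants: 8 1-phenylethylammonium (1R,2R,3S,4R)-1,3-dimethyl-5-oxobicyclo[2.2.2]octane-2-carboxylate
Product: 10 (1R,4R)-4,6-dimethylbicyclo[2.2.2]oct-5-en-2-one, via free keto acid 9 (not isolated)
Conditions: 1 M HCl/EtOAc; then Pb(OAc)4, Cu(OAc)2 (cat.), pyridine, PhH, 80 °C
Reagents that add atoms: none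
Why: Kochi oxidative decarboxylation: the secondary radical left after loss of CO2 is oxidised by divalent copper with loss of its only β-hydrogen (on the methyl-bearing carbon, the bridgehead side has none), so only the C5=C6 alkene can form and the bridgeheads are untouched.

Step 5
Reactants: 11 3-methylbutan-2-one
Product: 12 (E)-3-methylbutan-2-one 2,4,6-triisopropylbenzenesulfonylhydrazone
Conditions: TrisNHNH2, MeOH, HCl (cat.), rt
Reagents that add atoms: 2,4,6-triisopropylbenzenesulfonohydrazide, CC(C)c1cc(C(C)C)c(S(=O)(=O)NN)c(C(C)C)c1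
Why: Acid-catalysed hydrazone condensation; the sulfonamide nitrogen sits anti to the isopropyl group, which directs the later deprotonation to the methyl group.

Step 6
Reactants: 12 (E)-3-methylbutan-2-one 2,4,6-triisopropylbenzenesulfonylhydrazone; 10 (1R,4R)-4,6-dimethylbicyclo[2.2.2]oct-5-en-2-one
Product: 15 (1R,2S,4R)-4,6-dimethyl-2-(3-methylbut-1-en-2-yl)bicyclo[2.2.2]oct-5-en-2-ol, via alkenyllithium 13 (not isolated), via alkenylcerium reagent 14 (not isolated)
Conditions: 12, n-BuLi (2.1 equiv), THF, −78 → 0 °C; CeCl3, −78 °C; 10, −78 °C; aq. NH4Cl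
Reagents that add atoms: none
Why: The Shapiro reaction gives the less substituted alkenyllithium, and its weakly basic cerium reagent adds 1,2 to the enolisable ketone from the face syn to the C5=C6 bridge, because the other face is screened by the inward hydrogen on C7; this sets C2 (S) with the alkenyl group over the alkene bridge.

Step 7
Reactants: 15 (1R,2S,4R)-4,6-dimethyl-2-(3-methylbut-1-en-2-yl)bicyclo[2.2.2]oct-5-en-2-ol
Product: 18 (5S,10R)-cis-eudesm-3-en-8-one as a C7 epimer mixture, via potassium alkoxide 16 (not isolated), via potassium enolate 17 (not isolated)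
Conditions: KH, 18-crown-6, THF, 0 °C → rt; aq. NH4Cl, −78 °C
Reagents that add atoms: none
Why: Deprotonation gives the potassium alkoxide, which weakens the cage C1–C2 bond, and a [3,3] sigmatropic shift through the boat-like array held by the cage joins the alkenyl CH2 to cage C5 as C1–C2 breaks, giving the C7=C8 enolate and the C3=C4 alkene; this is the anionic oxy-Cope rearrangement of a 2-alkenylbicyclo[2.2.2]oct-5-en-2-ol, a known entry to cis-fused octalones. Ring B (C5–C10) is closed by the six-centre pericyclic shift itself, and ring A is the cyclohexene that remains of the cage. C5 is set by suprafacial bond formation on the face of the cage alkene that faces the carbinol bridge, the side from which C9 already leaves C10, so H5 ends up cis to C14, while C10 is carried over from the resolved cage. The step needs the alkenyl group syn to the alkene bridge and a single cage enantiomer, secured in steps 6 and 3, and release of cage strain together with enolate formation should make it irreversible. C7 is not fixed here: protonation of the enolate should favour the convex β face and give mainly the 7α-isopropyl epimer, and the equilibrium at this stage is not expected to favour either epimer strongly, so 18 is carried on as a mixture.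

Step 8
Reactants: 18 (5S,10R)-cis-eudesm-3-en-8-one as a C7 epimer mixture
Product: 21 4α-acetoxy-3α-hydroxy-cis-eudesman-8-one as a C7 epimer mixture, via iodo acetate 19 (not isolated), via acetoxonium ion 20 (not isolated)
Conditions: I2, AgOAc, AcOH, rt; then H2O, 90 °C
Reagents that add atoms: silver acetate, CC(=O)[O-].[Ag+]; water, O
Why: Woodward cis-hydroxylation: the iodonium ion should form on the β face because ring B (C6 on C5 or C9 on C10, depending on the ring conformer) screens the α face, acetate opens it anti at the tertiary C4, the acetate then displaces the 3β-iodide with inversion to the cis-fused 3α,4α-acetoxonium ion, and water opens this to the hydroxy acetate, so both C–O bonds lie on the α face (C3 R, C4 S).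

Step 9
Reactants: 21 4α-acetoxy-3α-hydroxy-cis-eudesman-8-one as a C7 epimer mixture
Product: 22 (3R,4S,5S,7R,10R)-3,4-dihydroxy-cis-eudesman-8-one
Conditions: K2CO3 (0.3 equiv), MeOH, rt
Reagents that add atoms: none
Why: Base-catalysed transesterification frees the diol from either monoacetate regioisomer, and reversible enolisation equilibrates C7 to the 7β-isopropyl epimer (R), the only one with an equatorial isopropyl in the ring conformer that the 4β-methyl group enforces to avoid a 1,3-diaxial C14/C15 contact.

Step 10
Reactants: 22 (3R,4S,5S,7R,10R)-3,4-dihydroxy-cis-eudesman-8-one; 23 angelic acid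
Product: 25 (3R,4S,5S,7R,10R)-3-angeloyloxy-4-hydroxy-cis-eudesman-8-one, via mixed anhydride 24 (not isolated)
Conditions: 23, 2,4,6-Cl3C6H2COCl, Et3N, PhMe, rt; then 22, 75 °C
Reagents that add atoms: none
Why: Yamaguchi esterification: the alcohol attacks the less hindered angeloyl carbonyl of the mixed anhydride, only the secondary equatorial 3-OH reacts while the axial tertiary 4-OH stays free, and leaving out DMAP should hold back isomerisation of the Z-ester to the tiglate.

Step 11
Reactants: 25 (3R,4S,5S,7R,10R)-3-angeloyloxy-4-hydroxy-cis-eudesman-8-one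
Product: 26 (3R,4S,5S,7R,10R)-4-acetoxy-3-angeloyloxy-cis-eudesman-8-one (CNP0322180.1)
Conditions: Ac2O, Sc(OTf)3 (5 mol %), MeCN, −20 → 0 °C
Reagents that add atoms: acetic anhydride, CC(=O)OC(C)=O
Why: Lewis-acid-catalysed acylation with an anhydride is a known way to esterify hindered tertiary alcohols at low temperature, where the ketone, the Z-alkene of the angelate and the C7 configuration should all survive.

## Compound list

1 | 3-methylcyclohex-2-en-1-one | CC1=CC(=O)CCC1 | starting material
2 | methyl (E)-but-2-enoate | C/C=C/C(=O)OC | starting material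
3 | lithium 5-methylcyclohexa-1,5-dien-1-olate | [Li]OC1=CCCC(C)=C1 | intermediate
4 | lithium enolate of methyl 3-(4-methyl-2-oxocyclohex-3-en-1-yl)butanoate (racemic, one enantiomer drawn) | CC1=CC(=O)[C@H](CC1)[C@H](C)C=C(OC)O[Li] | intermediate
5 | lithium enolate of keto ester 6 (racemic, one enantiomer drawn) | C[C@]12CC[C@H]([C@H](C)[C@H]1C(=O)OC)C(O[Li])=C2 | intermediate
6 | methyl rac-(1R,2R,3S,4R)-1,3-dimethyl-5-oxobicyclo[2.2.2]octane-2-carboxylate (racemic, one enantiomer drawn) | C[C@]12CC[C@H]([C@H](C)[C@H]1C(=O)OC)C(=O)C2 | intermediate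
7 | rac-(1R,2R,3S,4R)-1,3-dimethyl-5-oxobicyclo[2.2.2]octane-2-carboxylic acid (racemic, one enantiomer drawn) | C[C@]12CC[C@H]([C@H](C)[C@H]1C(=O)O)C(=O)C2 | intermediate
8 | 1-phenylethylammonium (1R,2R,3S,4R)-1,3-dimethyl-5-oxobicyclo[2.2.2]octane-2-carboxylate (single diastereomer; configuration of the amine not encoded in the SMILES here or in step 3) | C[C@]12CC[C@H]([C@H](C)[C@H]1C(=O)[O-])C(=O)C2.CC([NH3+])c1ccccc1 | intermediate
9 | (1R,2R,3S,4R)-1,3-dimethyl-5-oxobicyclo[2.2.2]octane-2-carboxylic acid (single enantiomer) | C[C@]12CC[C@H]([C@H](C)[C@H]1C(=O)O)C(=O)C2 | intermediate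
10 | (1R,4R)-4,6-dimethylbicyclo[2.2.2]oct-5-en-2-one | C[C@]12CC[C@H](C(C)=C1)C(=O)C2 | intermediate
11 | 3-methylbutan-2-one | CC(C)C(C)=O | starting material
12 | (E)-3-methylbutan-2-one 2,4,6-triisopropylbenzenesulfonylhydrazone | C/C(=N\NS(=O)(=O)c1c(C(C)C)cc(C(C)C)cc1C(C)C)C(C)C | intermediate
13 | 3-methylbut-1-en-2-yllithium | [Li]C(=C)C(C)C | intermediate
14 | dichloro(3-methylbut-1-en-2-yl)cerium | CC(C)C(=C)[Ce](Cl)Cl | intermediate
15 | (1R,2S,4R)-4,6-dimethyl-2-(3-methylbut-1-en-2-yl)bicyclo[2.2.2]oct-5-en-2-ol (alkenyl group syn to the alkene bridge) | C[C@]12CC[C@H](C(C)=C1)[C@](O)(C(=C)C(C)C)C2 | intermediate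
16 | potassium alkoxide of 15 | C[C@]12CC[C@H](C(C)=C1)[C@](O[K])(C(=C)C(C)C)C2 | intermediate
17 | potassium (5S,10R)-cis-eudesma-3,7-dien-8-olate | C=1CC[C@]2(C)CC(O[K])=C(C(C)C)C[C@@H]2C=1C | intermediate
18 | (5S,10R)-cis-eudesm-3-en-8-one, C7 epimer mixture (H5 cis to C14) | C=1CC[C@]2(C)CC(=O)C(C(C)C)C[C@@H]2C=1C | intermediate
19 | 4α-acetoxy-3β-iodo-cis-eudesman-8-one, C7 epimer mixture | I[C@H]1CC[C@]2(C)CC(=O)C(C(C)C)C[C@@H]2[C@]1(C)OC(C)=O | intermediate
20 | 3α,4α-(2-methyl-1,3-dioxolan-2-ylium) ion of cis-eudesman-8-one, acetate salt, C7 epimer mixture | CC1=[O+][C@@H]2CC[C@]3(C)CC(=O)C(C(C)C)C[C@@H]3[C@]2(C)O1.CC(=O)[O-] | intermediate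
21 | 4α-acetoxy-3α-hydroxy-cis-eudesman-8-one, C7 epimer mixture (may contain the 3-acetate isomer) | O[C@@H]1CC[C@]2(C)CC(=O)C(C(C)C)C[C@@H]2[C@]1(C)OC(C)=O | intermediate
22 | (3R,4S,5S,7R,10R)-3,4-dihydroxy-cis-eudesman-8-one (3α,4α-diol, 7β-isopropyl) | O[C@@H]1CC[C@]2(C)CC(=O)[C@@H](C(C)C)C[C@@H]2[C@]1(C)O | intermediate
23 | angelic acid, (Z)-2-methylbut-2-enoic acid | C/C=C(/C)C(=O)O | starting material
24 | angelic 2,4,6-trichlorobenzoic anhydride | C/C=C(/C)C(=O)OC(=O)c1c(Cl)cc(Cl)cc1Cl | intermediate
25 | (3R,4S,5S,7R,10R)-3-angeloyloxy-4-hydroxy-cis-eudesman-8-one | C/C=C(/C)C(=O)O[C@@H]1CC[C@]2(C)CC(=O)[C@@H](C(C)C)C[C@@H]2[C@]1(C)O | intermediate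
26 | (3R,4S,5S,7R,10R)-4-acetoxy-3-angeloyloxy-cis-eudesman-8-one, CNP0322180.1 | C/C=C(/C)C(=O)O[C@@H]1CC[C@]2(C)CC(=O)[C@@H](C(C)C)C[C@@H]2[C@]1(C)OC(C)=O | target

Total step count: 11
Longest linear sequence: 10 steps (steps 1–4 and 6–11; step 5 prepares the hydrazone on a side branch)

## Steps most likely to fail

Step 8 (Woodward cis-hydroxylation). What may go wrong is attack of the iodine electrophile on the α face, or on both faces. This is most likely for the 7α-isopropyl epimer, whose ring conformer holds C14 axially over the β face. Anti opening and acetoxonium closure would then put the oxygens on the β face; iodination next to the ketone is a second drain. Fallback: from 18, osmium-catalysed dihydroxylation (OsO4 cat., NMO, acetone/H2O, rt) adds both oxygens in one suprafacial cycloaddition to the face the electrophile prefers. In the failure case that is the α face, so it should give the C7-epimeric 3α,4α-dihydroxy-cis-eudesman-8-one F1. K2CO3 in MeOH then equilibrates C7, and the route is rejoined at 22. The two hydroxylations are stereocomplementary, so one of them should serve whichever face proves open.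

Step 11 (acetylation of the tertiary hydroxyl). What may go wrong is slow acylation of the axial tertiary hydroxyl beside the angelate, with Lewis-acid-induced migration of the angeloyl group to O4 or ionisation and elimination at C4. Fallback: from 22, MeC(OMe)3 with PPTS (CH2Cl2, rt) should give the cyclic 3α,4α-orthoacetate F2. Mild aqueous acid (AcOH/H2O, rt) opens such orthoesters under stereoelectronic control to the ester of the axial oxygen, here the tertiary O4, which should give (3R,4S,5S,7R,10R)-4-acetoxy-3-hydroxy-cis-eudesman-8-one F3. Angeloylation of its free 3-OH with mixed anhydride 24 under the conditions of step 10 then leads to 26.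

Step 3 (salt resolution). What may go wrong is co-crystallisation of the two diastereomeric salts, so that the acid does not become enantiopure. Fallback: from 7, Steglich esterification with (R)-pantolactone (DCC, DMAP, CH2Cl2) should give two covalent diastereomers, the (R)-pantolactonyl ester of the (1R,2R,3S,4R)-acid F4 and the (R)-pantolactonyl ester of the (1S,2S,3R,4S)-acid F5, to be separated by chromatography or crystallisation. LiOH (THF/H2O, 0 °C), then HCl, cleaves F4 to the free acid 9, which enters the decarboxylation of step 4.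

## Further compounds

F1 | step 8 | 3α,4α-dihydroxy-cis-eudesman-8-one, C7 epimer mixture | O[C@@H]1CC[C@]2(C)CC(=O)C(C(C)C)C[C@@H]2[C@]1(C)O
F2 | step 11 | 3α,4α-O-(1-methoxyethylidene) derivative of diol 22 (cyclic orthoacetate, orthoester carbon unassigned) | COC1(C)O[C@@H]2CC[C@]3(C)CC(=O)[C@@H](C(C)C)C[C@@H]3[C@]2(C)O1
F3 | step 11 | (3R,4S,5S,7R,10R)-4-acetoxy-3-hydroxy-cis-eudesman-8-one | O[C@@H]1CC[C@]2(C)CC(=O)[C@@H](C(C)C)C[C@@H]2[C@]1(C)OC(C)=O
F4 | step 3 | (R)-pantolactonyl (1R,2R,3S,4R)-1,3-dimethyl-5-oxobicyclo[2.2.2]octane-2-carboxylate | C[C@]12CC[C@H]([C@H](C)[C@H]1C(=O)O[C@H]3C(=O)OCC3(C)C)C(=O)C2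
F5 | step 3 | (R)-pantolactonyl (1S,2S,3R,4S)-1,3-dimethyl-5-oxobicyclo[2.2.2]octane-2-carboxylate | C[C@@]12CC[C@@H]([C@@H](C)[C@@H]1C(=O)O[C@H]3C(=O)OCC3(C)C)C(=O)C2
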